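At 43 min the midnight run has made 62.5% of its charge and the noon run 32.7%, about twice the share, which looks second order in starting material. Yet we shall reckon an order of one.

| flask | starting material | target | time |
|---|---|---|---|
| noon | 300 mM |  |  |
| winter | 300 mM | 90.0 mM |  |
| midnight | 600 mM |  |  |
| dusk | 75.0 mM |  | 68 min |

| run | time / min | [target] / mM |
|---|---|---|
| noon run | 2.4 | 6 |
| noon run | 7.4 | 2 |
| noon run | 14 | 19 |
| noon run | 22 | 25 |
| noon run | 32 | 61 |
| noon run | 43 | 98 |
| noon run | 55 | 122 |
| noon run | 68 | 159 |
| winter run | 2.4 | 98 |
| winter run | 7.4 | 131 |
| winter run | 14 | 178 |
| winter run | 22 | 237 |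
| winter run | 32 | 283 |
| winter run | 43 | 330 |
| winter run | 55 | 329 |
| winter run | 68 | 350 |
| midnight run | 2.4 | 13 |
| midnight run | 7.4 | 18 |
| midnight run | 14 | 57 |
| midnight run | 22 | 126 |
| midnight run | 32 | 249 |
| midnight run | 43 | 375 |
| midnight run | 55 | 448 |
| midnight run | 68 | 478 |

(standard deviation of a reading: 4 mM)

1. order of the initial rate in [starting material], near the charge of the noon run, the rate being that where two percent of its starting material are target (one fixed amount of target, the same in the runs compared)
2. target in the dusk run at 68 min, as a share of the starting material charged

- Overall: starting material -> target.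
- Constant volume, constant temperature.
- An order is taken over about fifteen percent of the charge, up and down.

By 7.4 min the seeded winter run has made 41.0 mM, more than noon's 2 mM, so target makes target: autocatalysis. Let f be the share of charge made and s the share left:

df/dt = s(a + gf), with g = κ × charge

At a fixed amount of target, rate follows starting material, so our order is one. But g for midnight is twice noon's, which is why the shares spread at 43 min though our order is one.

From winter between 7.4 min and 22 min, with mean target 184 mM:

κ = 1.92 × 10⁻⁴ mM⁻¹ min⁻¹

From midnight at 14 min:

a = 0.00273 min⁻¹

Winter's last reading falls 13.3% of its charge short of the total. Taking s as one up to 22 min gives a leak: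

λ = 0.00606 min⁻¹

For dusk, κ × charge × time comes to 0.977. This is our carried quantity, the growth number G, the e-foldings of target that κ, the charge and the time give at full starting material. We go round with f = (a/g)(exp(G s̄) − 1) and s̄ = (1 − f/2)/(1 + λt/2), starting from s̄ = 1:

f = 31.5%

f = 18.6%

f = 20.6%

We commit to the last. The forecast gives 1.3 (0.8 to 2) and 18% (9% to 30%), saying “I lean low because the late rates fall short”.

The simulation gives an order of 1.1 and 22.5% for dusk.

    starting material → target (0.003156 min⁻¹)
    starting material + target → 2 target (0.1854 L mol⁻¹ min⁻¹)
    starting material → decomposed substrate (0.005766 min⁻¹)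

In the noon run the direct step and the decomposition ran from the first minute, with starting material at 300 mM, and the step through target joined as target gathered. Noon had made target to half its charge at 63.9 min, with G at 3.67, and midnight at 36.0 min, with G at 4.14, whereas dusk had G at 0.977 by 68 min, with 22.5% of its charge made.

The runs stem from a simulated flask with made-up constants, noise included.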